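## The problem

The target is a sesquineolignan. An erythro-guaiacylglycerol unit (ring A, C7''–C9'') is joined through the oxygen on C8'' to C4 of ring B of (−)-pinoresinol. Pinoresinol is a cis-fused 3,7-dioxabicyclo[3.3.0]octane with ring B on C7 and ring C on C7', both exo. Six stereocentres must be set: 7R, 8S, 7'R and 8'S in the bicycle, 7''R and 8''S in the side chain.

Inside the bicycle the centres can control one another. An aryl group on C7 can push a substituent on C8' to the other face of a ring, the cis fusion at C8/C8' follows once a second five-membered ring is closed, and C7' can be left to a closure through a benzylic cation. The two side-chain centres are too far from the core to feel it and need reagent control.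

Rings B and C are both guaiacyl rings and differ only in that ring B is etherified. Any dimerisation logic makes them identical, so they must carry different protecting groups from the start.

The benzylic C–O bonds at C7, C7' and C7'' are para to oxygen. They ionise in acid (epimerisation at C7/C7', erythro–threo scrambling at C7'') and are open to hydrogenolysis, and the free phenols are easily oxidised, so the late steps must be neutral and mild.

The structural handle for the key step is the tetrahydrofuran made of the ring oxygen, C7, C8, C8' and C9'. It carries the one-carbon branch C9 on C8, next to C8'. This is the pattern left when a six-membered ketone, with C9 as the ring carbonyl between C8 and C8', expels that carbon from the ring.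

## Retrosynthesis

**Side chain, C7''–C8''.** Target 31 is first traced to its bis(benzyl ether) 30, then the aldol bond C7''–C8'' is cut to give aryloxyacetyl imide 26 and aldehyde 7. The neighbouring cut at O–C8'' would ask the hindered phenol 21 to displace a leaving group at a secondary carbon beside a benzylic carbinol. A reduction of an α-aryloxy β-keto ester would ask a catalyst or enzyme to accept the whole lignan as α-substituent. The boron aldol of 26 gives only the syn (threo) adduct 28, with C8'' correct and C7'' wrong, so C7'' is inverted (29) before the auxiliary is cleaved (30). The precursor 26 lacks ring A and both side-chain stereocentres. The forward steps must override any bias from the remote lignan and invert a benzylic carbinol cleanly.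

**Aryl ether, O4–C8''.** Imide 26 is cut at the phenol oxygen into phenol 21 and bromoacetyl imide 25, itself from oxazolidinone 22 and acid bromide 23. At this stage C8'' is a primary, carbonyl-activated carbon, so the ether is made by a simple SN2 reaction before any stereocentre exists there. The precursor 21 is the core with ring B free and ring C still benzylated.

**Second ring, C7'–O.** Phenol 21 comes from allyl ether 20, and 20 is opened at the C7'–O bond to diol 19. Cutting at C9–O instead would need an SN2 closure with a fixed C7' configuration. The benzylic cut lets both C7' epimers converge through one cation. The precursor has one ring and one controlled stereocentre less. The forward closure must be kinetic, exo-selective and must not disturb C7.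

**C9–O7' acyl bond as a relay.** Diol 19 is the hydride reduction product of lactone 18, and 18 arises from ester 16 through hydroxy ester 17. The lactone is chosen over a direct ester reduction because only the C8 epimer with the ester cis to the C8' arm can close it. This converts the uncontrolled C8 of 16 into the required cis fusion. The forward step needs C8 to epimerise under base without opening the tetrahydrofuran.

**Key disconnection, C8–C8'.** Ester 16 is traced through ketene 15 to 3-diazotetrahydropyran-4-one 14 by breaking C8–C8' and rejoining C8' to C9. A direct five-ring closure would have to set the 2,4-trans relation kinetically. On the six-membered ketone the same relation is the 2,5-trans, diequatorial arrangement, reachable by equilibration next to the carbonyl. The precursor is a pyranone available by cycloaddition. The forward step must shift C8' with retention and avoid carbene side reactions.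

**C8'–C7' aldol bond and the diazo group.** Diazo ketone 14 comes from ketone 11 by diazo transfer at C8. Ketone 11 comes from aldol adduct 9 through silyl ether 10, and 9 is cut at C8'–C7' into dihydropyranone 6 and aldehyde 7. Using the enone of 6 for a reductive aldol fixes the enolate regiochemistry, which deprotonation of a saturated pyranone would not. The precursor 6 has one stereocentre and one aryl ring. The forward sequence must bring C8' trans to the C7 aryl group and place the diazo group only at C8.

**Pyranone, O–C9' and C7–C8.** Dihydropyranone 6 is cut into aldehyde 3 and diene 4, and 3 into vanillin 1 and allyl bromide 2. The catalytic asymmetric hetero-Diels–Alder reaction sets C7, the centre that controls the rest of the core, from achiral materials. The allyl ether marks ring B from the first step.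

## Roads not taken

**Alternative 1:** The cut removes the C8''–O4 and C7''–C8'' bonds together and returns (−)-pinoresinol monoacetate A1, ethyl diazoacetate A2 and vanillin acetate A3.
- Forward key step: a dirhodium tetracarboxylate turns A2 into a carbenoid, the phenol of A1 adds to give an oxonium ylide, and a chiral phosphoric acid steers its aldol-type capture by A3 to the erythro β-hydroxy ester A4. Ester reduction and deacetylation would finish.
- Merits: the whole side chain with both stereocentres appears in one convergent step, no ring is built, and the target is about three steps from A1.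
- Weak points: A1 must be made from (−)-pinoresinol A5, the less accessible antipode of a C2-symmetric bisphenol, by statistical mono-acylation. Ylides from acceptor-only diazo esters such as A2 usually collapse by proton transfer to the O–H insertion product before they are trapped, and the electron-rich aldehyde A3 is a slow trap. Erythro/threo and absolute control rest on the acid catalyst alone.
- Comparison: in step count this road is clearly better. The chosen plan offers instead stereocentres set by reaction classes of predictable sense, rings B and C that differ from step 1 so that no statistical step occurs, and independence from a supply of A5.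

**Alternative 2:** The cut opens both C7–O and C7'–O bonds and joins C7 to C7', leading back to the all-trans cyclobutane diol A6, the reduced head-to-head [2+2] dimer of a protected cinnamate.
- Forward key step: anodic one-electron oxidation of an aryl ring weakens the C7–C7' bond, the cyclobutane opens, and the two hydroxymethyl groups capture C7 and C7' to close both tetrahydrofurans, giving (−)-pinoresinol dibenzyl ether A7.
- Merits: the bicycle appears in one step, C8 and C8' are already set in A6, and the sequence to A7 is very short.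
- Weak points: A7 has the same benzyl ether on rings B and C, so the side chain can be attached only after a statistical mono-debenzylation. The absolute configuration of A6 needs an enantioselective head-to-head photodimerisation or a resolution. The product is as easily oxidised as the substrate, so over-oxidation and exo/endo leakage at C7/C7' are likely.
- Comparison: for the furofuran alone this road is shorter and would be preferred for pinoresinol itself. For this unsymmetrically etherified target the chosen plan supplies two distinguishable rings and catalyst-controlled configuration at C7, at the price of more steps.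

**Alternative 3:** The cut severs C7–C8 and C8'–C7' around a butenolide, giving dithiane A8 (from aldehyde 3), 5-menthyloxybutenolide A9 and aldehyde 7.
- Forward key step: lithiated A8 adds to the β-carbon of A9 anti to the acetal substituent and the lactone enolate is captured by 7 trans to the new group, giving butanolide A10. Hydride reduction, dithiane hydrolysis, carbonyl reduction and a double cyclisation would lead to 20.
- Merits: conjugate addition–aldol on such acetal butenolides is well precedented, sets C8 and C8' in one step, keeps rings B and C distinct, and the count to 20 is probably no higher than in the chosen plan.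
- Weak points: the dithiane must be hydrolysed beside an allyl ether and two electron-rich arenes. Both benzylic centres, C7 and C7', are then formed together in one cationic double cyclisation. The chiral information is stoichiometric and needs the less common antipode of the terpene auxiliary.
- Comparison: in precedent and probably in length this road is at least equal. The chosen plan offers C7 fixed early by a catalytic step and never ionised, only one benzylic centre left to the last closure, and no sulfur removal.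

Key step: step 6

## Route

Assumptions (remarks on the chemistry):
- The catalyst from (R)-BINOL and Ti(Oi-Pr)4 is taken to deliver diene 4 to the Re face of aldehyde 3 and so to give (R)-6; if the sense is opposite, (S)-BINOL is used and nothing else changes.
- Epimers that converge later carry one number and are named and drawn as one isomer: 9 and 10 as the 2,5-cis ketones expected from axial attack (any trans isomer is already of type 11), 16 and 17 as the (3R) ester (the 3S epimer accompanies it and is corrected in step 7), and 9 to 19 as the (R)-carbinol at C7' (the S epimer behaves alike and is erased in step 9).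
- Aldehyde 7 and oxazolidinone 22 are taken as commercial.

Step 1
Reactants: 1 vanillin; 2 allyl bromide
Product: 3 4-(allyloxy)-3-methoxybenzaldehyde
Conditions: K2CO3, DMF, 25 °C
Reagents that add atoms: none
Why: Williamson ether synthesis, SN2 attack of the phenoxide of 1 on 2; the allyl ether marks ring B for selective release in step 10.

Step 2
Reactants: 3 4-(allyloxy)-3-methoxybenzaldehyde; 4 (E)-1-methoxy-3-(trimethylsilyloxy)buta-1,3-diene
Product: 6 (R)-2-[4-(allyloxy)-3-methoxyphenyl]-2,3-dihydro-4H-pyran-4-one, via Mukaiyama aldol adduct 5 (not isolated)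
Conditions: Ti(Oi-Pr)4 (10 mol %), (R)-BINOL (20 mol %), 4 Å MS, Et2O, −20 °C; then CF3CO2H, CH2Cl2, 0 °C
Reagents that add atoms: none
Why: Catalytic asymmetric hetero-Diels–Alder annulation of an aromatic aldehyde with a 1-alkoxy-3-silyloxy diene, run in its stepwise Mukaiyama aldol–cyclisation form; the BINOL complex of tetravalent titanium shields one face of the bound aldehyde so that Re-face attack sets C7 as R, and acid closes the ring with loss of methanol and the silyl group.

Step 3
Reactants: 6 (R)-2-[4-(allyloxy)-3-methoxyphenyl]-2,3-dihydro-4H-pyran-4-one; 7 4-(benzyloxy)-3-methoxybenzaldehyde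
Product: 9 (2R,5R)-2-[4-(allyloxy)-3-methoxyphenyl]-5-[(R)-[4-(benzyloxy)-3-methoxyphenyl](hydroxy)methyl]tetrahydro-4H-pyran-4-one, via lithium enolate 8 (not isolated)
Conditions: LiBH(s-Bu)3, THF, −78 °C; then 7, −78 °C; AcOH
Reagents that add atoms: none
Why: Reductive aldol: 1,4-hydride addition to the vinylogous ester gives the enolate at C8' only, which adds to 7 and forms the C8'–C7' bond. Axial attack on the half-chair enolate is expected to give mainly the 2,5-cis ketone; C8' is corrected in step 4 and the C7' configuration is irrelevant because it is erased in step 9.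

Step 4
Reactants: 9 (2R,5R)-2-[4-(allyloxy)-3-methoxyphenyl]-5-[(R)-[4-(benzyloxy)-3-methoxyphenyl](hydroxy)methyl]tetrahydro-4H-pyran-4-one
Product: 11 (2R,5S)-2-[4-(allyloxy)-3-methoxyphenyl]-5-[(R)-[4-(benzyloxy)-3-methoxyphenyl][(tert-butyldimethylsilyl)oxy]methyl]tetrahydro-4H-pyran-4-one, via cis silyl ether 10 (not isolated)
Conditions: TBSOTf, 2,6-lutidine, CH2Cl2, −78 °C; then DBU (0.2 equiv), CH2Cl2, 25 °C
Reagents that add atoms: tert-butyldimethylsilyl trifluoromethanesulfonate, CC(C)(C)[Si](C)(C)OS(=O)(=O)C(F)(F)F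
Why: Silylation of the aldol hydroxyl blocks retro-aldol cleavage; base-mediated epimerisation α to the ketone then moves the C8' substituent to the equatorial position, so the equatorial C7 aryl group sets C8' trans to itself under thermodynamic control.

Step 5
Reactants: 11 (2R,5S)-2-[4-(allyloxy)-3-methoxyphenyl]-5-[(R)-[4-(benzyloxy)-3-methoxyphenyl][(tert-butyldimethylsilyl)oxy]methyl]tetrahydro-4H-pyran-4-one
Product: 14 (2S,5S)-2-[4-(allyloxy)-3-methoxyphenyl]-5-[(R)-[4-(benzyloxy)-3-methoxyphenyl][(tert-butyldimethylsilyl)oxy]methyl]-3-diazotetrahydro-4H-pyran-4-one, via lithium enolate 12 (not isolated), via trifluoroacetyl ketone 13 (not isolated)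
Conditions: LiN(SiMe3)2, THF, −78 °C; CF3CO2CH2CF3; aq. HCl; then MsN3, Et3N, H2O, MeCN, 25 °C
Reagents that add atoms: methanesulfonyl azide, CS(=O)(=O)N=[N+]=[N-]
Why: Detrifluoroacetylative diazo transfer: kinetic deprotonation takes the C8 methylene rather than the hindered C8' methine, Claisen-type trifluoroacetylation activates that position, and the sulfonyl azide transfers N2 with loss of the trifluoroacetyl group. No stereocentre is formed; the C7 descriptor changes to S only because the diazo carbon outranks the aryl group.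

Step 6
Reactants: 14 (2S,5S)-2-[4-(allyloxy)-3-methoxyphenyl]-5-[(R)-[4-(benzyloxy)-3-methoxyphenyl][(tert-butyldimethylsilyl)oxy]methyl]-3-diazotetrahydro-4H-pyran-4-one
Product: 16 methyl (2R,3R,4S)-2-[4-(allyloxy)-3-methoxyphenyl]-4-[(R)-[4-(benzyloxy)-3-methoxyphenyl][(tert-butyldimethylsilyl)oxy]methyl]tetrahydrofuran-3-carboxylate, via ketene 15 (not isolated)
Conditions: hν (365 nm), MeOH, 0 °C
Reagents that add atoms: methanol, CO
Why: Photochemical Wolff rearrangement used as a ring contraction. Excitation of the diazo ketone, which the ring holds s-cis, expels N2 in concert with the 1,2-shift of C8' from the carbonyl carbon C9 to the diazo carbon C8 and gives ketene 15; methanol adds to the ketene and the ester enol ketonises to 16. The closest known reaction type is the light-induced six-to-five contraction of cyclic 2-diazo ketones to cycloalkane- and oxacycloalkanecarboxylates. The tetrahydrofuran (O, C7, C8, C8', C9') is closed by contraction, not by cyclisation: the new ring bond C8–C8' comes from the suprafacial alkyl shift and C9 leaves the ring as the ester carbon. C8' migrates with retention and C7 is untouched, so the 2,5-trans relation of 14 becomes the 2,4-trans relation of 16. The new centre C8 is created by protonation of the ester enol and is not controlled here; both epimers are expected and converge in step 7. The step needs migration to outrun carbene chemistry (O–H insertion of methanol, hydride shift from C7) and the arene chromophores to stay unexcited; the enforced s-cis geometry favours the concerted path, and 365 nm light should be absorbed by the diazo ketone only. Regiochemistry is fixed, since C8' is the only carbon on the carbonyl apart from the diazo carbon.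

Step 7
Reactants: 16 methyl (2R,3R,4S)-2-[4-(allyloxy)-3-methoxyphenyl]-4-[(R)-[4-(benzyloxy)-3-methoxyphenyl][(tert-butyldimethylsilyl)oxy]methyl]tetrahydrofuran-3-carboxylate
Product: 18 (3R,3aS,6R,6aR)-6-[4-(allyloxy)-3-methoxyphenyl]-3-[4-(benzyloxy)-3-methoxyphenyl]tetrahydro-1H,3H-furo[3,4-c]furan-1-one, via hydroxy ester 17 (not isolated)
Conditions: n-Bu4NF, THF, 0 → 25 °C; then KOt-Bu (0.2 equiv), 25 °C; AcOH
Reagents that add atoms: none
Why: Fluoride desilylation followed by alkoxide-catalysed epimerisation–lactonisation. Only the C8 epimer with the ester cis to the C8' carbinol arm can close the cis-fused γ-lactone, so reversible enolisation at C8 funnels both epimers into 18 and sets C8; the ring C–O bond lies near the enolate plane, which disfavours β-elimination.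

Step 8
Reactants: 18 (3R,3aS,6R,6aR)-6-[4-(allyloxy)-3-methoxyphenyl]-3-[4-(benzyloxy)-3-methoxyphenyl]tetrahydro-1H,3H-furo[3,4-c]furan-1-one
Product: 19 [(2R,3S,4S)-2-[4-(allyloxy)-3-methoxyphenyl]-4-[(R)-[4-(benzyloxy)-3-methoxyphenyl](hydroxy)methyl]tetrahydrofuran-3-yl]methanol
Conditions: LiAlH4, THF, 0 °C; aq. NaOH work-up
Reagents that add atoms: none
Why: Hydride reduction of a lactone to the 1,4-diol; the allyl and benzyl aryl ethers are inert and no stereocentre is touched.

Step 9
Reactants: 19 [(2R,3S,4S)-2-[4-(allyloxy)-3-methoxyphenyl]-4-[(R)-[4-(benzyloxy)-3-methoxyphenyl](hydroxy)methyl]tetrahydrofuran-3-yl]methanol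
Product: 20 (1R,3aS,4R,6aS)-1-[4-(allyloxy)-3-methoxyphenyl]-4-[4-(benzyloxy)-3-methoxyphenyl]tetrahydro-1H,3H-furo[3,4-c]furan
Conditions: camphorsulfonic acid (10 mol %), CH2Cl2, 0 °C
Reagents that add atoms: none
Why: Acid-catalysed SN1 cycloetherification: the para-alkoxybenzylic alcohol ionises to a quinone-methide-like cation that the C9 hydroxyl captures in a 5-exo closure. The aryl group takes the exo position on the convex face of the forming bicycle under kinetic control, so both C7' epimers give the 7'R product.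

Step 10
Reactants: 20 (1R,3aS,4R,6aS)-1-[4-(allyloxy)-3-methoxyphenyl]-4-[4-(benzyloxy)-3-methoxyphenyl]tetrahydro-1H,3H-furo[3,4-c]furan
Product: 21 4-[(1R,3aS,4R,6aS)-4-[4-(benzyloxy)-3-methoxyphenyl]tetrahydro-1H,3H-furo[3,4-c]furan-1-yl]-2-methoxyphenol
Conditions: Pd(PPh3)4 (5 mol %), morpholine, THF, 25 °C
Reagents that add atoms: none
Why: Tsuji–Trost deallylation: zerovalent palladium ionises the allyl aryl ether and morpholine takes up the allyl group; benzyl ether and benzylic ring ethers are not affected.

Step 11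
Reactants: 22 (R)-4-benzyloxazolidin-2-one; 23 bromoacetyl bromide
Product: 25 (R)-4-benzyl-3-(2-bromoacetyl)oxazolidin-2-one, via lithium oxazolidinide 24 (not isolated)
Conditions: n-BuLi, THF, −78 °C; then 23, −78 → 0 °C
Reagents that add atoms: none
Why: N-Acylation of a lithiated oxazolidinone by an acid bromide; the acyl bromide reacts far faster than the alkyl bromide.

Step 12
Reactants: 21 4-[(1R,3aS,4R,6aS)-4-[4-(benzyloxy)-3-methoxyphenyl]tetrahydro-1H,3H-furo[3,4-c]furan-1-yl]-2-methoxyphenol; 25 (R)-4-benzyl-3-(2-bromoacetyl)oxazolidin-2-one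
Product: 26 (R)-4-benzyl-3-[2-[4-[(1R,3aS,4R,6aS)-4-[4-(benzyloxy)-3-methoxyphenyl]tetrahydro-1H,3H-furo[3,4-c]furan-1-yl]-2-methoxyphenoxy]acetyl]oxazolidin-2-one
Conditions: K2CO3, acetone, 25 °C
Reagents that add atoms: none
Why: Williamson ether synthesis on a carbonyl-activated primary bromide; SN2 displacement is much faster than attack of the phenoxide on the imide carbonyl groups.

Step 13
Reactants: 26 (R)-4-benzyl-3-[2-[4-[(1R,3aS,4R,6aS)-4-[4-(benzyloxy)-3-methoxyphenyl]tetrahydro-1H,3H-furo[3,4-c]furan-1-yl]-2-methoxyphenoxy]acetyl]oxazolidin-2-one; 7 4-(benzyloxy)-3-methoxybenzaldehyde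
Product: 28 (R)-4-benzyl-3-[(2R,3S)-3-[4-(benzyloxy)-3-methoxyphenyl]-2-[4-[(1R,3aS,4R,6aS)-4-[4-(benzyloxy)-3-methoxyphenyl]tetrahydro-1H,3H-furo[3,4-c]furan-1-yl]-2-methoxyphenoxy]-3-hydroxypropanoyl]oxazolidin-2-one, via boron enolate 27 (not isolated)
Conditions: n-Bu2BOTf, i-Pr2NEt, CH2Cl2, −78 → 0 °C; then 7, −78 → 0 °C; pH 7 buffer, MeOH, H2O2
Reagents that add atoms: none
Why: Evans syn aldol of a glycolate-type imide: the Z boron enolate reacts through a Zimmerman–Traxler chair on the face away from the auxiliary benzyl group. This sets C8'' in its final arrangement (R here, S once the acyl carbon is CH2OH) and C7'' as the syn, threo epimer (S), which step 14 inverts.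

Step 14
Reactants: 28 (R)-4-benzyl-3-[(2R,3S)-3-[4-(benzyloxy)-3-methoxyphenyl]-2-[4-[(1R,3aS,4R,6aS)-4-[4-(benzyloxy)-3-methoxyphenyl]tetrahydro-1H,3H-furo[3,4-c]furan-1-yl]-2-methoxyphenoxy]-3-hydroxypropanoyl]oxazolidin-2-one
Product: 29 (1R,2R)-3-[(R)-4-benzyl-2-oxooxazolidin-3-yl]-1-[4-(benzyloxy)-3-methoxyphenyl]-2-[4-[(1R,3aS,4R,6aS)-4-[4-(benzyloxy)-3-methoxyphenyl]tetrahydro-1H,3H-furo[3,4-c]furan-1-yl]-2-methoxyphenoxy]-3-oxopropyl 4-nitrobenzoate
Conditions: PPh3, DIAD, 4-O2NC6H4CO2H, toluene, 0 → 25 °C
Reagents that add atoms: 4-nitrobenzoic acid, OC(=O)c1ccc(cc1)[N+](=O)[O-]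
Why: Mitsunobu inversion: the carboxylate displaces the alkoxyphosphonium group at C7'' by SN2, turning the threo adduct into the erythro series (C7'' now R). A(1,3) strain in the imide keeps the C8'' hydrogen out of alignment with the carbonyl and so disfavours elimination.

Step 15
Reactants: 29 (1R,2R)-3-[(R)-4-benzyl-2-oxooxazolidin-3-yl]-1-[4-(benzyloxy)-3-methoxyphenyl]-2-[4-[(1R,3aS,4R,6aS)-4-[4-(benzyloxy)-3-methoxyphenyl]tetrahydro-1H,3H-furo[3,4-c]furan-1-yl]-2-methoxyphenoxy]-3-oxopropyl 4-nitrobenzoate
Product: 30 (1R,2S)-1-[4-(benzyloxy)-3-methoxyphenyl]-2-[4-[(1R,3aS,4R,6aS)-4-[4-(benzyloxy)-3-methoxyphenyl]tetrahydro-1H,3H-furo[3,4-c]furan-1-yl]-2-methoxyphenoxy]propane-1,3-diol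
Conditions: LiBH4, THF–MeOH, 0 → 25 °C
Reagents that add atoms: none
Why: Reductive cleavage of the N-acyloxazolidinone to the primary alcohol with concurrent reduction of the 4-nitrobenzoate; neither stereocentre is touched and the auxiliary is recovered.

Step 16
Reactants: 30 (1R,2S)-1-[4-(benzyloxy)-3-methoxyphenyl]-2-[4-[(1R,3aS,4R,6aS)-4-[4-(benzyloxy)-3-methoxyphenyl]tetrahydro-1H,3H-furo[3,4-c]furan-1-yl]-2-methoxyphenoxy]propane-1,3-diol
Product: 31 (1R,2S)-1-(4-hydroxy-3-methoxyphenyl)-2-[4-[(1R,3aS,4R,6aS)-4-(4-hydroxy-3-methoxyphenyl)tetrahydro-1H,3H-furo[3,4-c]furan-1-yl]-2-methoxyphenoxy]propane-1,3-diol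
Conditions: H2 (1 atm), Pd/C (10 wt % Pd), NaHCO3, EtOAc–MeOH, 25 °C
Reagents that add atoms: none
Why: Hydrogenolysis of two aryl benzyl ethers, which is much faster than cleavage of the benzylic ring ethers or the benzylic alcohol; the hydrogen carbonate buffer removes traces of acid that would promote those cleavages.

## Compound list

1 | vanillin (4-hydroxy-3-methoxybenzaldehyde) | COc1cc(C=O)ccc1O | starting material
2 | allyl bromide | C=CCBr | starting material
3 | 4-(allyloxy)-3-methoxybenzaldehyde | COc1cc(C=O)ccc1OCC=C | intermediate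
4 | (E)-1-methoxy-3-(trimethylsilyloxy)buta-1,3-diene | CO/C=C/C(=C)O[Si](C)(C)C | starting material
5 | (R,E)-5-[4-(allyloxy)-3-methoxyphenyl]-1-methoxy-5-(trimethylsilyloxy)pent-1-en-3-one | CO/C=C/C(=O)C[C@@H](O[Si](C)(C)C)c1ccc(OCC=C)c(OC)c1 | intermediate
6 | (R)-2-[4-(allyloxy)-3-methoxyphenyl]-2,3-dihydro-4H-pyran-4-one | COc1cc(ccc1OCC=C)[C@@H]2OC=CC(=O)C2 | intermediate
7 | 4-(benzyloxy)-3-methoxybenzaldehyde | COc1cc(C=O)ccc1OCc2ccccc2 | starting material
8 | lithium (R)-2-[4-(allyloxy)-3-methoxyphenyl]-3,6-dihydro-2H-pyran-4-olate | COc1cc(ccc1OCC=C)[C@@H]2OCC=C([O-])C2.[Li+] | intermediate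
9 | (2R,5R)-2-[4-(allyloxy)-3-methoxyphenyl]-5-[(R)-[4-(benzyloxy)-3-methoxyphenyl](hydroxy)methyl]tetrahydro-4H-pyran-4-one | COc1cc(ccc1OCC=C)[C@@H]2OC[C@H]([C@@H](O)c3ccc(OCc4ccccc4)c(OC)c3)C(=O)C2 | intermediate
10 | (2R,5R)-2-[4-(allyloxy)-3-methoxyphenyl]-5-[(R)-[4-(benzyloxy)-3-methoxyphenyl][(tert-butyldimethylsilyl)oxy]methyl]tetrahydro-4H-pyran-4-one | COc1cc(ccc1OCC=C)[C@@H]2OC[C@H]([C@@H](O[Si](C)(C)C(C)(C)C)c3ccc(OCc4ccccc4)c(OC)c3)C(=O)C2 | intermediate
11 | (2R,5S)-2-[4-(allyloxy)-3-methoxyphenyl]-5-[(R)-[4-(benzyloxy)-3-methoxyphenyl][(tert-butyldimethylsilyl)oxy]methyl]tetrahydro-4H-pyran-4-one | COc1cc(ccc1OCC=C)[C@@H]2OC[C@@H]([C@@H](O[Si](C)(C)C(C)(C)C)c3ccc(OCc4ccccc4)c(OC)c3)C(=O)C2 | intermediate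
12 | lithium (2R,5S)-2-[4-(allyloxy)-3-methoxyphenyl]-5-[(R)-[4-(benzyloxy)-3-methoxyphenyl][(tert-butyldimethylsilyl)oxy]methyl]-5,6-dihydro-2H-pyran-4-olate | COc1cc(ccc1OCC=C)[C@@H]2OC[C@@H]([C@@H](O[Si](C)(C)C(C)(C)C)c3ccc(OCc4ccccc4)c(OC)c3)C([O-])=C2.[Li+] | intermediate
13 | (2R,5S)-2-[4-(allyloxy)-3-methoxyphenyl]-5-[(R)-[4-(benzyloxy)-3-methoxyphenyl][(tert-butyldimethylsilyl)oxy]methyl]-3-(trifluoroacetyl)tetrahydro-4H-pyran-4-one (C3 enolised, not defined) | COc1cc(ccc1OCC=C)[C@@H]2OC[C@@H]([C@@H](O[Si](C)(C)C(C)(C)C)c3ccc(OCc4ccccc4)c(OC)c3)C(=O)C2C(=O)C(F)(F)F | intermediate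
14 | (2S,5S)-2-[4-(allyloxy)-3-methoxyphenyl]-5-[(R)-[4-(benzyloxy)-3-methoxyphenyl][(tert-butyldimethylsilyl)oxy]methyl]-3-diazotetrahydro-4H-pyran-4-one | COc1cc(ccc1OCC=C)[C@@H]2OC[C@@H]([C@@H](O[Si](C)(C)C(C)(C)C)c3ccc(OCc4ccccc4)c(OC)c3)C(=O)C2=[N+]=[N-] | intermediate
15 | (2S,4S)-2-[4-(allyloxy)-3-methoxyphenyl]-4-[(R)-[4-(benzyloxy)-3-methoxyphenyl][(tert-butyldimethylsilyl)oxy]methyl]-3-(oxomethylidene)tetrahydrofuran (ketene) | COc1cc(ccc1OCC=C)[C@@H]2OC[C@@H]([C@@H](O[Si](C)(C)C(C)(C)C)c3ccc(OCc4ccccc4)c(OC)c3)C2=C=O | intermediate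
16 | methyl (2R,3R,4S)-2-[4-(allyloxy)-3-methoxyphenyl]-4-[(R)-[4-(benzyloxy)-3-methoxyphenyl][(tert-butyldimethylsilyl)oxy]methyl]tetrahydrofuran-3-carboxylate | COc1cc(ccc1OCC=C)[C@@H]2OC[C@@H]([C@@H](O[Si](C)(C)C(C)(C)C)c3ccc(OCc4ccccc4)c(OC)c3)[C@H]2C(=O)OC | intermediate
17 | methyl (2R,3R,4S)-2-[4-(allyloxy)-3-methoxyphenyl]-4-[(R)-[4-(benzyloxy)-3-methoxyphenyl](hydroxy)methyl]tetrahydrofuran-3-carboxylate | COc1cc(ccc1OCC=C)[C@@H]2OC[C@@H]([C@@H](O)c3ccc(OCc4ccccc4)c(OC)c3)[C@H]2C(=O)OC | intermediate
18 | (3R,3aS,6R,6aR)-6-[4-(allyloxy)-3-methoxyphenyl]-3-[4-(benzyloxy)-3-methoxyphenyl]tetrahydro-1H,3H-furo[3,4-c]furan-1-one | COc1cc(ccc1OCC=C)[C@@H]2OC[C@@H]3[C@H]2C(=O)O[C@H]3c4ccc(OCc5ccccc5)c(OC)c4 | intermediate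
19 | [(2R,3S,4S)-2-[4-(allyloxy)-3-methoxyphenyl]-4-[(R)-[4-(benzyloxy)-3-methoxyphenyl](hydroxy)methyl]tetrahydrofuran-3-yl]methanol | COc1cc(ccc1OCC=C)[C@@H]2OC[C@@H]([C@@H](O)c3ccc(OCc4ccccc4)c(OC)c3)[C@H]2CO | intermediate
20 | (1R,3aS,4R,6aS)-1-[4-(allyloxy)-3-methoxyphenyl]-4-[4-(benzyloxy)-3-methoxyphenyl]tetrahydro-1H,3H-furo[3,4-c]furan | COc1cc(ccc1OCC=C)[C@@H]2OC[C@@H]3[C@H]2CO[C@H]3c4ccc(OCc5ccccc5)c(OC)c4 | intermediate
21 | 4-[(1R,3aS,4R,6aS)-4-[4-(benzyloxy)-3-methoxyphenyl]tetrahydro-1H,3H-furo[3,4-c]furan-1-yl]-2-methoxyphenol | COc1cc(ccc1O)[C@@H]2OC[C@@H]3[C@H]2CO[C@H]3c4ccc(OCc5ccccc5)c(OC)c4 | intermediate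
22 | (R)-4-benzyloxazolidin-2-one | O=C1N[C@H](Cc2ccccc2)CO1 | starting material
23 | bromoacetyl bromide | BrCC(Br)=O | starting material
24 | lithium salt of (R)-4-benzyloxazolidin-2-one | [Li+].O=C1[N-][C@H](Cc2ccccc2)CO1 | intermediate
25 | (R)-4-benzyl-3-(2-bromoacetyl)oxazolidin-2-one | BrCC(=O)N1C(=O)OC[C@H]1Cc2ccccc2 | intermediate
26 | (R)-4-benzyl-3-[2-[4-[(1R,3aS,4R,6aS)-4-[4-(benzyloxy)-3-methoxyphenyl]tetrahydro-1H,3H-furo[3,4-c]furan-1-yl]-2-methoxyphenoxy]acetyl]oxazolidin-2-one | COc1cc(ccc1OCC(=O)N2C(=O)OC[C@H]2Cc3ccccc3)[C@@H]4OC[C@@H]5[C@H]4CO[C@H]5c6ccc(OCc7ccccc7)c(OC)c6 | intermediate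
27 | (Z)-O-dibutylboryl enolate of 26 | CCCCB(CCCC)O/C(=C\Oc1ccc(cc1OC)[C@@H]2OC[C@@H]3[C@H]2CO[C@H]3c4ccc(OCc5ccccc5)c(OC)c4)N6C(=O)OC[C@H]6Cc7ccccc7 | intermediate
28 | (R)-4-benzyl-3-[(2R,3S)-3-[4-(benzyloxy)-3-methoxyphenyl]-2-[4-[(1R,3aS,4R,6aS)-4-[4-(benzyloxy)-3-methoxyphenyl]tetrahydro-1H,3H-furo[3,4-c]furan-1-yl]-2-methoxyphenoxy]-3-hydroxypropanoyl]oxazolidin-2-one | O=C(N1C(=O)OC[C@H]1Cc2ccccc2)[C@H](Oc3ccc(cc3OC)[C@@H]4OC[C@@H]5[C@H]4CO[C@H]5c6ccc(OCc7ccccc7)c(OC)c6)[C@@H](O)c8ccc(OCc9ccccc9)c(OC)c8 | intermediate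
29 | (1R,2R)-3-[(R)-4-benzyl-2-oxooxazolidin-3-yl]-1-[4-(benzyloxy)-3-methoxyphenyl]-2-[4-[(1R,3aS,4R,6aS)-4-[4-(benzyloxy)-3-methoxyphenyl]tetrahydro-1H,3H-furo[3,4-c]furan-1-yl]-2-methoxyphenoxy]-3-oxopropyl 4-nitrobenzoate | O=C(N1C(=O)OC[C@H]1Cc2ccccc2)[C@H](Oc3ccc(cc3OC)[C@@H]4OC[C@@H]5[C@H]4CO[C@H]5c6ccc(OCc7ccccc7)c(OC)c6)[C@H](OC(=O)c8ccc(cc8)[N+](=O)[O-])c8ccc(OCc9ccccc9)c(OC)c8 | intermediate
30 | (1R,2S)-1-[4-(benzyloxy)-3-methoxyphenyl]-2-[4-[(1R,3aS,4R,6aS)-4-[4-(benzyloxy)-3-methoxyphenyl]tetrahydro-1H,3H-furo[3,4-c]furan-1-yl]-2-methoxyphenoxy]propane-1,3-diol | OC[C@H](Oc1ccc(cc1OC)[C@@H]2OC[C@@H]3[C@H]2CO[C@H]3c4ccc(OCc5ccccc5)c(OC)c4)[C@H](O)c6ccc(OCc7ccccc7)c(OC)c6 | intermediate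
31 | (1R,2S)-1-(4-hydroxy-3-methoxyphenyl)-2-[4-[(1R,3aS,4R,6aS)-4-(4-hydroxy-3-methoxyphenyl)tetrahydro-1H,3H-furo[3,4-c]furan-1-yl]-2-methoxyphenoxy]propane-1,3-diol | COc1cc([C@@H](O)[C@H](CO)Oc2ccc([C@@H]3OC[C@@H]4[C@H]3CO[C@H]4c3ccc(O)c(OC)c3)cc2OC)ccc1O | target

## Step count and least certain steps

Total step count: 16. Longest linear sequence: 15 steps (1 to 31 through steps 1–10 and 12–16; step 11 is a one-step branch).

**Step 6 (key step).** The most likely failure is loss of nitrogen to a free keto carbene before C8' migrates. That carbene would be intercepted by methanol (O–H insertion) or would undergo a hydride shift from C7. A second danger is competing light absorption by the aryl ethers, with photo-Claisen rearrangement of the allyl ether if short wavelengths reach the sample. The fallback removes the external nucleophile and lets the C7' oxygen trap the ketene. Starting from 14, buffered desilylation (n-Bu4NF, AcOH, THF) gives the hydroxy diazo ketone F1. Irradiation of F1 at 365 nm in MeCN should give the ketene, which the neighbouring hydroxyl captures to form the cis-fused lactone directly. This sets C8 in the same event and rejoins the route at 18, replacing steps 6 and 7.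

**Step 4.** During base equilibration the C8' enolate can expel the β-silyloxy group (E1cB loss of silanol), and enolisation toward C8 can open the ring by retro-oxa-Michael reaction, which would also erode C7. Epimerisation may also stop short. The fallback sets C8' by kinetic protonation instead of equilibration. Starting from 6, iodination (I2, pyridine) gives the iodo enone F2. Nozaki–Hiyama–Kishi coupling of F2 with 7 (CrCl2 with catalytic NiCl2, DMF; divalent chromium) gives the hydroxy enone F3, and TBSOTf with 2,6-lutidine gives the silyl ether F4. Conjugate reduction of F4 with LiBH(s-Bu)3 at −78 °C and axial protonation of the enolate places the side chain equatorial and returns to the route at 11.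

**Step 9.** Under acid the benzylic ether bonds of the product, and the C7–O bond already present, can ionise again, which drifts C7 or C7' toward the endo-aryl isomers. Closure of the minor carbinol epimer may also be slow. The fallback keeps the C7'–O bond intact and makes no benzylic cation. It starts from the 7'R epimer of lactone 18, separated from its epimer at that stage. Reduction with i-Bu2AlH at −78 °C gives the lactol F5, and Et3SiH with BF3·OEt2 at −78 °C removes the lactol hydroxyl through the non-benzylic oxocarbenium ion at C9. This rejoins the route at 20 and replaces steps 8 and 9.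

**Step 14.** The activated alcohol can eliminate across C7''–C8'' instead of being displaced, or ionise at the electron-rich benzylic carbon so that inversion is incomplete. The β-acyloxy imide 29 may also eliminate the carboxylate in step 15. The fallback inverts after the auxiliary is gone, when no acidic hydrogen remains at C8''. Starting from 28, LiBH4 gives the threo diol F6. A Mitsunobu reaction with excess 4-nitrobenzoic acid, PPh3 and DIAD esterifies the primary hydroxyl and inverts C7'', giving the bis(4-nitrobenzoate) F7. Methanolysis (K2CO3, MeOH) returns to the route at 30, replacing steps 14 and 15.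

## Further compounds

F1 | step 6 | (2S,5S)-2-[4-(allyloxy)-3-methoxyphenyl]-5-[(R)-[4-(benzyloxy)-3-methoxyphenyl](hydroxy)methyl]-3-diazotetrahydro-4H-pyran-4-one | COc1cc(ccc1OCC=C)[C@@H]2OC[C@@H]([C@@H](O)c3ccc(OCc4ccccc4)c(OC)c3)C(=O)C2=[N+]=[N-]
F2 | step 4 | (R)-2-[4-(allyloxy)-3-methoxyphenyl]-5-iodo-2,3-dihydro-4H-pyran-4-one | COc1cc(ccc1OCC=C)[C@@H]2OC=C(I)C(=O)C2
F3 | step 4 | (2R)-2-[4-(allyloxy)-3-methoxyphenyl]-5-[[4-(benzyloxy)-3-methoxyphenyl](hydroxy)methyl]-2,3-dihydro-4H-pyran-4-one (both carbinol epimers) | COc1cc(ccc1OCC=C)[C@@H]2OC=C(C(O)c3ccc(OCc4ccccc4)c(OC)c3)C(=O)C2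
F4 | step 4 | (2R)-2-[4-(allyloxy)-3-methoxyphenyl]-5-[[4-(benzyloxy)-3-methoxyphenyl][(tert-butyldimethylsilyl)oxy]methyl]-2,3-dihydro-4H-pyran-4-one (both carbinol epimers) | COc1cc(ccc1OCC=C)[C@@H]2OC=C(C(O[Si](C)(C)C(C)(C)C)c3ccc(OCc4ccccc4)c(OC)c3)C(=O)C2
F5 | step 9 | (3R,3aS,6R,6aR)-6-[4-(allyloxy)-3-methoxyphenyl]-3-[4-(benzyloxy)-3-methoxyphenyl]tetrahydro-1H,3H-furo[3,4-c]furan-1-ol (both anomers) | COc1cc(ccc1OCC=C)[C@@H]2OC[C@@H]3[C@H]2C(O)O[C@H]3c4ccc(OCc5ccccc5)c(OC)c4
F6 | step 14 | (1S,2S)-1-[4-(benzyloxy)-3-methoxyphenyl]-2-[4-[(1R,3aS,4R,6aS)-4-[4-(benzyloxy)-3-methoxyphenyl]tetrahydro-1H,3H-furo[3,4-c]furan-1-yl]-2-methoxyphenoxy]propane-1,3-diol | OC[C@H](Oc1ccc(cc1OC)[C@@H]2OC[C@@H]3[C@H]2CO[C@H]3c4ccc(OCc5ccccc5)c(OC)c4)[C@@H](O)c6ccc(OCc7ccccc7)c(OC)c6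
F7 | step 14 | (1R,2S)-1-[4-(benzyloxy)-3-methoxyphenyl]-2-[4-[(1R,3aS,4R,6aS)-4-[4-(benzyloxy)-3-methoxyphenyl]tetrahydro-1H,3H-furo[3,4-c]furan-1-yl]-2-methoxyphenoxy]propane-1,3-diyl bis(4-nitrobenzoate) | [O-][N+](=O)c1ccc(cc1)C(=O)OC[C@H](Oc2ccc(cc2OC)[C@@H]3OC[C@@H]4[C@H]3CO[C@H]4c5ccc(OCc6ccccc6)c(OC)c5)[C@H](OC(=O)c7ccc(cc7)[N+](=O)[O-])c8ccc(OCc9ccccc9)c(OC)c8
A1 | alternative 1 | (−)-pinoresinol monoacetate (ring C acetate) | COc1cc(ccc1O)[C@@H]2OC[C@@H]3[C@H]2CO[C@H]3c4ccc(OC(C)=O)c(OC)c4
A2 | alternative 1 | ethyl diazoacetate | CCOC(=O)C=[N+]=[N-]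
A3 | alternative 1 | vanillin acetate (4-formyl-2-methoxyphenyl acetate) | COc1cc(C=O)ccc1OC(C)=O
A4 | alternative 1 | ethyl erythro-3-(4-acetoxy-3-methoxyphenyl)-3-hydroxy-2-[(ring C O-acetyl (−)-pinoresinol)-4-yloxy]propanoate | COc1cc([C@@H](O)[C@H](C(=O)OCC)Oc2ccc([C@@H]3OC[C@@H]4[C@H]3CO[C@H]4c5ccc(OC(C)=O)c(OC)c5)cc2OC)ccc1OC(C)=O
A5 | alternative 1 | (−)-pinoresinol | COc1cc(ccc1O)[C@@H]2OC[C@@H]3[C@H]2CO[C@H]3c4ccc(O)c(OC)c4
A6 | alternative 2 | [(1S,2S,3R,4R)-3,4-bis[4-(benzyloxy)-3-methoxyphenyl]cyclobutane-1,2-diyl]dimethanol | OC[C@@H]1[C@@H](CO)[C@H](c2ccc(OCc3ccccc3)c(OC)c2)[C@H]1c4ccc(OCc5ccccc5)c(OC)c4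
A7 | alternative 2 | (−)-pinoresinol dibenzyl ether | COc1cc(ccc1OCc2ccccc2)[C@@H]3OC[C@@H]4[C@H]3CO[C@H]4c5ccc(OCc6ccccc6)c(OC)c5
A8 | alternative 3 | 2-[4-(allyloxy)-3-methoxyphenyl]-1,3-dithiane | COc1cc(ccc1OCC=C)C2SCCCS2
A9 | alternative 3 | (S)-5-[(1S,2R,5S)-2-isopropyl-5-methylcyclohexyloxy]furan-2(5H)-one | O=C1C=C[C@@H](O[C@H]2C[C@@H](C)CC[C@@H]2C(C)C)O1
A10 | alternative 3 | trans-3,4-disubstituted 5-menthyloxybutanolide with the ring B dithiane on C8 and the ring C carbinol on C8' (one carbinol epimer drawn) | O=C1[C@@H]([C@@H](O)c2ccc(OCc3ccccc3)c(OC)c2)[C@H](C4(SCCCS4)c5ccc(OCC=C)c(OC)c5)[C@@H](O[C@H]6C[C@@H](C)CC[C@@H]6C(C)C)O1
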